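**Retrosynthetic overview**
1. Target 36 comes from alcohol 31 by late C9 angeloylation and allylic oxidation of the isopropenyl group at C15; the exo-methylene comes from a CH2OH group by mesylate elimination.
2. The cyclohexane (ring B) is closed last, at C5–C6, by an intramolecular carbonyl-ene reaction of aldehyde 24; C6 is then inverted by oxidation and LiBH(s-Bu)3 reduction.
3. Key disconnection C9–C10: intermolecular allylboration of lactone aldehyde 11 with the (Z)-γ,γ-disubstituted allylboronate 18, which sets C9–OH and the methyl/vinyl quaternary C10.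
4. Aldehyde 11 comes from (R)-butenolide 4 (chiral pool, C8) by trans conjugate vinylation (C7) and a formaldehyde aldol (C13); boronate 18 comes from propargyl alcohol by syn-methylcupration of an ynoate.
5. Ring order: γ-lactone (ring A, step 2) first, cyclohexane (ring B, step 21) second.

Abbreviations: TBS = tert-butyldimethylsilyl, TBDPS = tert-butyldiphenylsilyl, PMB = 4-methoxybenzyl, pin = pinacolato. Ring intermediates carry elemane numbering (C1=C2 vinyl and C14 methyl on C10; C3/C4/C15 on C5; C11–C13 in the lactone).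

Assumption: enolates, alkoxides, acetylides and cuprate adducts that are quenched within the same operation are treated as part of the step and carry no number.

**Route**

Step 1
Reactants: 1 methyl (4S)-2,2-dimethyl-1,3-dioxolane-4-carboxylate
Product: 3 methyl (2Z)-3-[(4R)-2,2-dimethyl-1,3-dioxolan-4-yl]prop-2-enoate, via aldehyde 2 (not isolated)
Conditions: i-Bu2AlH, CH2Cl2, −78 °C; then Ph3P=CHCO2Me, MeOH, −78 → 0 °C
Reagents that add atoms: methyl (triphenylphosphoranylidene)acetate, COC(=O)C=P(c1ccccc1)(c1ccccc1)c1ccccc1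
Why: Cold i-Bu2AlH stops at the aldehyde and the stabilised ylide in methanol gives the Z-enoate (Z-selective Wittig olefination of an α-alkoxy aldehyde); the stereocentre is carried over from the chiral pool.

Step 2
Reactants: 3 methyl (2Z)-3-[(4R)-2,2-dimethyl-1,3-dioxolan-4-yl]prop-2-enoate
Product: 4 (5R)-5-(hydroxymethyl)furan-2(5H)-one
Conditions: H2SO4 (cat.), MeOH/H2O, rt
Reagents that add atoms: none
Why: Acid removes the acetonide and the secondary hydroxyl of the Z-enoate lactonises (intramolecular transesterification) to ring A without touching the stereocentre that becomes C8.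

Step 3
Reactants: 4 (5R)-5-(hydroxymethyl)furan-2(5H)-one
Product: 5 (5R)-5-(TBSO-methyl)furan-2(5H)-one
Conditions: TBSCl, imidazole, CH2Cl2, 0 °C → rt
Reagents that add atoms: tert-butyldimethylsilyl chloride, CC(C)(C)[Si](C)(C)Cl
Why: Standard silylation of the primary alcohol gives the bulky C5 substituent that steers the next addition.

Step 4
Reactants: 5 (5R)-5-(TBSO-methyl)furan-2(5H)-one
Product: 6 (4S,5R)-5-(TBSO-methyl)-4-ethenyloxolan-2-one
Conditions: CH2=CHMgBr, CuBr·SMe2 (10 mol %), THF, −78 °C; NH4Cl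
Reagents that add atoms: vinylmagnesium bromide, C=C[Mg]Br
Why: Copper-catalysed conjugate addition to the butenolide occurs on the face opposite the C5 substituent, so the vinyl group (future C6) ends up trans and C7 is set.

Step 5
Reactants: 6 (4S,5R)-5-(TBSO-methyl)-4-ethenyloxolan-2-one
Product: 7 (3S,4R,5R)-5-(TBSO-methyl)-4-ethenyl-3-(hydroxymethyl)oxolan-2-one
Conditions: LiN(i-Pr)2, THF, −78 °C; CH2O (g), −78 → −30 °C; NH4Cl
Reagents that add atoms: formaldehyde, C=O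
Why: Aldol reaction of the lactone lithium enolate with monomeric formaldehyde installs C13 anti to the adjacent vinyl group; this centre is removed again in step 26.

Step 6
Reactants: 7 (3S,4R,5R)-5-(TBSO-methyl)-4-ethenyl-3-(hydroxymethyl)oxolan-2-one
Product: 8 (3S,4R,5R)-5-(TBSO-methyl)-3-(TBDPSO-methyl)-4-ethenyloxolan-2-one
Conditions: TBDPSCl, imidazole, DMF, rt
Reagents that add atoms: tert-butyldiphenylsilyl chloride, CC(C)(C)[Si](Cl)(c1ccccc1)c1ccccc1
Why: Silylation of the new primary alcohol with the more acid-stable TBDPS group allows the TBS ether to be removed selectively in the next step.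

Step 7
Reactants: 8 (3S,4R,5R)-5-(TBSO-methyl)-3-(TBDPSO-methyl)-4-ethenyloxolan-2-one
Product: 10 (3S,4R,5R)-3-(TBDPSO-methyl)-4-(dimethoxymethyl)-5-(hydroxymethyl)oxolan-2-one, via aldehyde 9 (not isolated)
Conditions: O3, CH2Cl2/MeOH, −78 °C; Me2S; then CSA (cat.), MeOH, 3 Å MS, rt
Reagents that add atoms: methanol, CO; ozone, [O-][O+]=O (oxygen of 9 only)
Why: Ozonolysis of the only alkene gives the C6 aldehyde, which acidic methanol converts to the dimethyl acetal while the primary TBS ether is methanolysed and the TBDPS ether survives; no stereocentre is affected.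

Step 8
Reactants: 10 (3S,4R,5R)-3-(TBDPSO-methyl)-4-(dimethoxymethyl)-5-(hydroxymethyl)oxolan-2-one
Product: 11 (2R,3R,4S)-4-(TBDPSO-methyl)-3-(dimethoxymethyl)-5-oxooxolane-2-carbaldehyde
Conditions: Dess–Martin periodinane, CH2Cl2, 0 °C → rt
Reagents that add atoms: none
Why: Dess–Martin oxidation under neutral conditions gives the α-acyloxy aldehyde (C9) without epimerising C8; it is used crude.

Step 9
Reactants: 12 prop-2-yn-1-ol
Product: 13 1-methoxy-4-[(prop-2-yn-1-yloxy)methyl]benzene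
Conditions: NaH, PMBCl, Bu4NI (cat.), THF, 0 °C → rt
Reagents that add atoms: 4-methoxybenzyl chloride, COc1ccc(CCl)cc1
Why: Williamson etherification protects the oxygen that will sit on C5.

Step 10
Reactants: 13 1-methoxy-4-[(prop-2-yn-1-yloxy)methyl]benzene
Product: 14 ethyl 4-(PMB-oxy)but-2-ynoate
Conditions: n-BuLi, THF, −78 °C; ClCO2Et
Reagents that add atoms: ethyl chloroformate, CCOC(=O)Cl
Why: C-acylation of the lithium acetylide gives the ynoate needed for stereodefined carbometalation.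

Step 11
Reactants: 14 ethyl 4-(PMB-oxy)but-2-ynoate
Product: 15 ethyl (2Z)-4-(PMB-oxy)-3-methylbut-2-enoate
Conditions: Me2CuLi (from CuI + 2 MeLi), THF, −78 °C; MeOH/NH4Cl quench at −78 °C
Reagents that add atoms: lithium dimethylcuprate, [Li+].C[Cu-]C
Why: syn-Carbocupration (conjugate addition) of the ynoate at −78 °C puts methyl and hydrogen cis, so CH2OPMB is cis to the ester and the Z geometry needed for the key step is fixed.

Step 12
Reactants: 15 ethyl (2Z)-4-(PMB-oxy)-3-methylbut-2-enoate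
Product: 16 (2Z)-4-(PMB-oxy)-3-methylbut-2-en-1-ol
Conditions: i-Bu2AlH, CH2Cl2, −78 °C
Reagents that add atoms: none
Why: 1,2-Reduction of the enoate gives the allylic alcohol with the double-bond geometry unchanged.

Step 13
Reactants: 16 (2Z)-4-(PMB-oxy)-3-methylbut-2-en-1-ol
Product: 17 1-({[(2Z)-4-chloro-2-methylbut-2-en-1-yl]oxy}methyl)-4-methoxybenzene
Conditions: NCS, Me2S, CH2Cl2, −20 → 0 °C
Reagents that add atoms: N-chlorosuccinimide, O=C1CCC(=O)N1Cl
Why: Corey–Kim chlorination displaces the activated primary allylic oxygen by SN2, without allylic transposition or E/Z scrambling.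

Step 14
Reactants: 17 1-({[(2Z)-4-chloro-2-methylbut-2-en-1-yl]oxy}methyl)-4-methoxybenzene
Product: 18 2-[(2Z)-4-(PMB-oxy)-3-methylbut-2-en-1-yl]-4,4,5,5-tetramethyl-1,3,2-dioxaborolane
Conditions: B2pin2, Pd2(dba)3 (2.5 mol %), THF, 60 °C
Reagents that add atoms: bis(pinacolato)diboron, CC1(C)OB(OC1(C)C)B1OC(C)(C)C(C)(C)O1
Why: Zerovalent palladium gives a π-allyl complex that is borylated at the primary terminus (Miyaura-type allylic borylation); the geometry is kept because isomerisation would have to pass through the tertiary terminus.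

Step 15
Reactants: 11 (2R,3R,4S)-4-(TBDPSO-methyl)-3-(dimethoxymethyl)-5-oxooxolane-2-carbaldehyde; 18 2-[(2Z)-4-(PMB-oxy)-3-methylbut-2-en-1-yl]-4,4,5,5-tetramethyl-1,3,2-dioxaborolane
Product: 19 (3S,4R,5R)-3-(TBDPSO-methyl)-4-(dimethoxymethyl)-5-[(1S,2S)-1-hydroxy-2-(PMB-oxymethyl)-2-methylbut-3-en-1-yl]oxolan-2-one
Conditions: toluene, 4 Å MS, 45 °C, 48 h; aq. NaHCO3
Reagents that add atoms: none
Why: Uncatalysed carbonyl allylboration through a closed chair (Zimmerman–Traxler) transition state joins the two fragments at C9–C10: the Z-CH2OPMB group sits axial, which puts C9–OH syn to CH2OPMB and anti to methyl at the new quaternary C10, and Felkin–Anh attack anti to the lactone C8–O bond gives the 8,9-anti relationship.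

Step 16
Reactants: 19 (3S,4R,5R)-3-(TBDPSO-methyl)-4-(dimethoxymethyl)-5-[(1S,2S)-1-hydroxy-2-(PMB-oxymethyl)-2-methylbut-3-en-1-yl]oxolan-2-one
Product: 20 (3S,4R,5R)-3-(TBDPSO-methyl)-4-(dimethoxymethyl)-5-[(1S,2S)-1-(TBSO)-2-(PMB-oxymethyl)-2-methylbut-3-en-1-yl]oxolan-2-one
Conditions: TBSOTf, 2,6-lutidine, CH2Cl2, −78 → 0 °C
Reagents that add atoms: tert-butyldimethylsilyl trifluoromethanesulfonate, CC(C)(C)[Si](C)(C)OS(=O)(=O)C(F)(F)F
Why: The silyl triflate is reactive enough for the hindered neopentyl-type C9 hydroxyl, and the low temperature spares the dimethyl acetal.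

Step 17
Reactants: 20 (3S,4R,5R)-3-(TBDPSO-methyl)-4-(dimethoxymethyl)-5-[(1S,2S)-1-(TBSO)-2-(PMB-oxymethyl)-2-methylbut-3-en-1-yl]oxolan-2-one
Product: 21 (3S,4R,5R)-3-(TBDPSO-methyl)-4-(dimethoxymethyl)-5-[(1S,2S)-1-(TBSO)-2-(hydroxymethyl)-2-methylbut-3-en-1-yl]oxolan-2-one
Conditions: DDQ, CH2Cl2/pH 7 buffer, 0 °C
Reagents that add atoms: none
Why: Oxidative cleavage of the PMB ether frees the C5 hydroxyl while silyl ethers, acetal and lactone are inert.

Step 18
Reactants: 21 (3S,4R,5R)-3-(TBDPSO-methyl)-4-(dimethoxymethyl)-5-[(1S,2S)-1-(TBSO)-2-(hydroxymethyl)-2-methylbut-3-en-1-yl]oxolan-2-one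
Product: 22 (3S,4R,5R)-3-(TBDPSO-methyl)-4-(dimethoxymethyl)-5-[(1S,2R)-1-(TBSO)-2-formyl-2-methylbut-3-en-1-yl]oxolan-2-one
Conditions: Dess–Martin periodinane, CH2Cl2, rt
Reagents that add atoms: none
Why: Dess–Martin oxidation gives the C5 aldehyde, which has no α-hydrogen and so cannot epimerise or eliminate.

Step 19
Reactants: 22 (3S,4R,5R)-3-(TBDPSO-methyl)-4-(dimethoxymethyl)-5-[(1S,2R)-1-(TBSO)-2-formyl-2-methylbut-3-en-1-yl]oxolan-2-one
Product: 23 (3S,4R,5R)-3-(TBDPSO-methyl)-4-(dimethoxymethyl)-5-[(1S,2S)-1-(TBSO)-2-ethenyl-2,4-dimethylpent-3-en-1-yl]oxolan-2-one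
Conditions: i-PrPPh3I, n-BuLi, THF, 0 °C; then 22 (1.2 equiv ylide), −78 → 0 °C
Reagents that add atoms: isopropyltriphenylphosphonium iodide, CC(C)[P+](c1ccccc1)(c1ccccc1)c1ccccc1.[I-]
Why: Wittig olefination with the non-stabilised isopropylidene ylide installs C4, C3 and C15 as the trisubstituted alkene needed for the ene reaction; the cold addition and small excess limit attack on the lactone.

Step 20
Reactants: 23 (3S,4R,5R)-3-(TBDPSO-methyl)-4-(dimethoxymethyl)-5-[(1S,2S)-1-(TBSO)-2-ethenyl-2,4-dimethylpent-3-en-1-yl]oxolan-2-one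
Product: 24 (2R,3R,4S)-2-[(1S,2S)-1-(TBSO)-2-ethenyl-2,4-dimethylpent-3-en-1-yl]-4-(TBDPSO-methyl)-5-oxooxolane-3-carbaldehyde
Conditions: PPTS, acetone/H2O, 45 °C
Reagents that add atoms: water, O
Why: Mild acid-catalysed acetal hydrolysis unveils the C6 aldehyde while the hindered silyl ethers and the trisubstituted alkene are untouched.

Step 21
Reactants: 24 (2R,3R,4S)-2-[(1S,2S)-1-(TBSO)-2-ethenyl-2,4-dimethylpent-3-en-1-yl]-4-(TBDPSO-methyl)-5-oxooxolane-3-carbaldehyde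
Product: 25 9α-(TBSO)-13-(TBDPSO)-6α-hydroxy-11βH-elema-1,3-dien-12,8α-olide
Conditions: Me2AlCl, CH2Cl2, −78 → −20 °C
Reagents that add atoms: none
Why: Lewis-acid-promoted type 1 intramolecular carbonyl-ene reaction (as in citronellal to isopulegol) closes ring B through a chair transition state with the trans-lactone bonds equatorial; this sets C5 with the isopropenyl group equatorial (β) and gives the equatorial 6α-alcohol.

Step 22
Reactants: 25 9α-(TBSO)-13-(TBDPSO)-6α-hydroxy-11βH-elema-1,3-dien-12,8α-olide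
Product: 26 9α-(TBSO)-13-(TBDPSO)-6-oxo-11βH-elema-1,3-dien-12,8α-olide
Conditions: Dess–Martin periodinane, CH2Cl2, 0 °C
Reagents that add atoms: none
Why: Neutral Dess–Martin oxidation gives the C6 ketone without conjugating the β,γ-alkene or eliminating the β-acyloxy group.

Step 23
Reactants: 26 9α-(TBSO)-13-(TBDPSO)-6-oxo-11βH-elema-1,3-dien-12,8α-olide
Product: 27 9α-(TBSO)-13-(TBDPSO)-6β-hydroxy-11βH-elema-1,3-dien-12,8α-olide
Conditions: LiBH(s-Bu)3, THF, −78 °C; AcOH at −78 °C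
Reagents that add atoms: none
Why: The bulky hydride attacks equatorially (the axial face is also blocked by the syn-axial C10 methyl), giving the axial 6β-alcohol cis to both neighbours, as in isopulegone to neoisopulegol; the cold acid quench prevents translactonisation.

Step 24
Reactants: 27 9α-(TBSO)-13-(TBDPSO)-6β-hydroxy-11βH-elema-1,3-dien-12,8α-olide
Product: 28 6β-acetoxy-9α-(TBSO)-13-(TBDPSO)-11βH-elema-1,3-dien-12,8α-olide
Conditions: Ac2O, DMAP (cat.), pyridine, 40 °C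
Reagents that add atoms: acetic anhydride, CC(=O)OC(C)=O
Why: DMAP-catalysed acylation of the only free hydroxyl installs the C6 acetate.

Step 25
Reactants: 28 6β-acetoxy-9α-(TBSO)-13-(TBDPSO)-11βH-elema-1,3-dien-12,8α-olide
Product: 29 6β-acetoxy-9α,13-dihydroxy-11βH-elema-1,3-dien-12,8α-olide
Conditions: HF·pyridine, THF/pyridine, 0 °C → rt
Reagents that add atoms: none
Why: Buffered fluoride removes both silyl ethers while acetate, lactone and alkenes are stable.

Step 26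
Reactants: 29 6β-acetoxy-9α,13-dihydroxy-11βH-elema-1,3-dien-12,8α-olide
Product: 31 6β-acetoxy-9α-hydroxyelema-1,3,11(13)-trien-12,8α-olide, via mesylate 30 (not isolated)
Conditions: MsCl, Et3N, CH2Cl2, −30 °C; then DBU, 0 °C → rt
Reagents that add atoms: none
Why: The primary C13 hydroxyl is mesylated selectively over the hindered axial C9 hydroxyl and E1cB elimination (Grieco-type α-methylenation) gives the α-methylene lactone.

Step 27
Reactants: 31 6β-acetoxy-9α-hydroxyelema-1,3,11(13)-trien-12,8α-olide; 32 (2Z)-2-methylbut-2-enoic acid (angelic acid)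
Product: 34 6β-acetoxy-9α-(angeloyloxy)elema-1,3,11(13)-trien-12,8α-olide, via mixed anhydride 33 (not isolated)
Conditions: 2,4,6-Cl3C6H2COCl, Et3N, toluene, rt; then 31, 80 °C
Reagents that add atoms: none
Why: Yamaguchi esterification through the trichlorobenzoyl mixed anhydride acylates the hindered C9 hydroxyl, and leaving out a nucleophilic catalyst keeps the Z (angelate) geometry.

Step 28
Reactants: 34 6β-acetoxy-9α-(angeloyloxy)elema-1,3,11(13)-trien-12,8α-olide
Product: 35 6β-acetoxy-9α-(angeloyloxy)-15-hydroxyelema-1,3,11(13)-trien-12,8α-olide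
Conditions: SeO2 (cat.), t-BuOOH, CH2Cl2, rt
Reagents that add atoms: tert-butyl hydroperoxide, CC(C)(C)OO (oxygen passed on by catalytic SeO2)
Why: Riley allylic oxidation (ene reaction then 2,3-shift) hydroxylates the methyl of the isopropenyl group, the only electron-rich alkene with allylic hydrogens; the vinyl group has none and the two enoates are deactivated.

Step 29
Reactants: 35 6β-acetoxy-9α-(angeloyloxy)-15-hydroxyelema-1,3,11(13)-trien-12,8α-olide
Product: 36 (5R,6S,7S,8R,9S,10S)-6-acetoxy-9-[(2Z)-2-methylbut-2-enoyloxy]-15-oxoelema-1,3,11(13)-trien-12,8-olide (target)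
Conditions: MnO2, CH2Cl2, rt
Reagents that add atoms: none
Why: MnO2 oxidises only the allylic primary alcohol to the α-substituted acrolein, leaving esters, lactone and all stereocentres untouched.

**Compound list**
1 | methyl (4S)-2,2-dimethyl-1,3-dioxolane-4-carboxylate | COC(=O)[C@@H]1COC(C)(C)O1 | starting material
2 | (4S)-2,2-dimethyl-1,3-dioxolane-4-carbaldehyde | O=C[C@@H]1COC(C)(C)O1 | intermediate (not isolated)
3 | methyl (2Z)-3-[(4R)-2,2-dimethyl-1,3-dioxolan-4-yl]prop-2-enoate | COC(=O)/C=C\[C@@H]1COC(C)(C)O1 | intermediate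
4 | (5R)-5-(hydroxymethyl)furan-2(5H)-one | OC[C@@H]1OC(=O)C=C1 | intermediate
5 | (5R)-5-{[tert-butyl(dimethyl)silyl]oxymethyl}furan-2(5H)-one | CC(C)(C)[Si](C)(C)OC[C@@H]1OC(=O)C=C1 | intermediate
6 | (4S,5R)-5-{[tert-butyl(dimethyl)silyl]oxymethyl}-4-ethenyloxolan-2-one | CC(C)(C)[Si](C)(C)OC[C@@H]1OC(=O)C[C@H]1C=C | intermediate
7 | (3S,4R,5R)-5-{[tert-butyl(dimethyl)silyl]oxymethyl}-4-ethenyl-3-(hydroxymethyl)oxolan-2-one | CC(C)(C)[Si](C)(C)OC[C@@H]1OC(=O)[C@H](CO)[C@H]1C=C | intermediate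
8 | (3S,4R,5R)-5-{[tert-butyl(dimethyl)silyl]oxymethyl}-3-{[tert-butyl(diphenyl)silyl]oxymethyl}-4-ethenyloxolan-2-one | CC(C)(C)[Si](C)(C)OC[C@@H]1OC(=O)[C@H](CO[Si](c2ccccc2)(c2ccccc2)C(C)(C)C)[C@H]1C=C | intermediate
9 | (2R,3R,4S)-2-{[tert-butyl(dimethyl)silyl]oxymethyl}-4-{[tert-butyl(diphenyl)silyl]oxymethyl}-5-oxooxolane-3-carbaldehyde | CC(C)(C)[Si](C)(C)OC[C@@H]1OC(=O)[C@H](CO[Si](c2ccccc2)(c2ccccc2)C(C)(C)C)[C@H]1C=O | intermediate (not isolated)
10 | (3S,4R,5R)-3-{[tert-butyl(diphenyl)silyl]oxymethyl}-4-(dimethoxymethyl)-5-(hydroxymethyl)oxolan-2-one | OC[C@@H]1OC(=O)[C@H](CO[Si](c2ccccc2)(c2ccccc2)C(C)(C)C)[C@H]1C(OC)OC | intermediate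
11 | (2R,3R,4S)-4-{[tert-butyl(diphenyl)silyl]oxymethyl}-3-(dimethoxymethyl)-5-oxooxolane-2-carbaldehyde | O=C[C@@H]1OC(=O)[C@H](CO[Si](c2ccccc2)(c2ccccc2)C(C)(C)C)[C@H]1C(OC)OC | intermediate
12 | prop-2-yn-1-ol | C#CCO | starting material
13 | 1-methoxy-4-[(prop-2-yn-1-yloxy)methyl]benzene | C#CCOCc1ccc(OC)cc1 | intermediate
14 | ethyl 4-[(4-methoxyphenyl)methoxy]but-2-ynoate | CCOC(=O)C#CCOCc1ccc(OC)cc1 | intermediate
15 | ethyl (2Z)-4-[(4-methoxyphenyl)methoxy]-3-methylbut-2-enoate | CCOC(=O)/C=C(/C)COCc1ccc(OC)cc1 | intermediate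
16 | (2Z)-4-[(4-methoxyphenyl)methoxy]-3-methylbut-2-en-1-ol | OC/C=C(/C)COCc1ccc(OC)cc1 | intermediate
17 | 1-({[(2Z)-4-chloro-2-methylbut-2-en-1-yl]oxy}methyl)-4-methoxybenzene | ClC/C=C(/C)COCc1ccc(OC)cc1 | intermediate
18 | 2-{(2Z)-4-[(4-methoxyphenyl)methoxy]-3-methylbut-2-en-1-yl}-4,4,5,5-tetramethyl-1,3,2-dioxaborolane | CC1(C)OB(C/C=C(/C)COCc2ccc(OC)cc2)OC1(C)C | intermediate
19 | (3S,4R,5R)-3-(TBDPSO-methyl)-4-(dimethoxymethyl)-5-[(1S,2S)-1-hydroxy-2-{[(4-methoxyphenyl)methoxy]methyl}-2-methylbut-3-en-1-yl]oxolan-2-one | C=C[C@](COCc1ccc(OC)cc1)(C)[C@H](O)[C@@H]1OC(=O)[C@H](CO[Si](c2ccccc2)(c2ccccc2)C(C)(C)C)[C@H]1C(OC)OC | intermediate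
20 | 9-O-TBS ether of 19, side chain (1S,2S)-1-(TBSO)-2-(PMB-oxymethyl)-2-methylbut-3-en-1-yl | C=C[C@](COCc1ccc(OC)cc1)(C)[C@H](O[Si](C)(C)C(C)(C)C)[C@@H]1OC(=O)[C@H](CO[Si](c2ccccc2)(c2ccccc2)C(C)(C)C)[C@H]1C(OC)OC | intermediate
21 | primary alcohol, side chain (1S,2S)-1-(TBSO)-2-(hydroxymethyl)-2-methylbut-3-en-1-yl on the (3S,4R,5R)-lactone | C=C[C@](CO)(C)[C@H](O[Si](C)(C)C(C)(C)C)[C@@H]1OC(=O)[C@H](CO[Si](c2ccccc2)(c2ccccc2)C(C)(C)C)[C@H]1C(OC)OC | intermediate
22 | aldehyde, side chain (1S,2R)-1-(TBSO)-2-formyl-2-methylbut-3-en-1-yl on the (3S,4R,5R)-lactone | C=C[C@](C=O)(C)[C@H](O[Si](C)(C)C(C)(C)C)[C@@H]1OC(=O)[C@H](CO[Si](c2ccccc2)(c2ccccc2)C(C)(C)C)[C@H]1C(OC)OC | intermediate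
23 | (3S,4R,5R)-3-(TBDPSO-methyl)-4-(dimethoxymethyl)-5-[(1S,2S)-1-(TBSO)-2-ethenyl-2,4-dimethylpent-3-en-1-yl]oxolan-2-one | C=C[C@](C=C(C)C)(C)[C@H](O[Si](C)(C)C(C)(C)C)[C@@H]1OC(=O)[C@H](CO[Si](c2ccccc2)(c2ccccc2)C(C)(C)C)[C@H]1C(OC)OC | intermediate
24 | (2R,3R,4S)-2-[(1S,2S)-1-(TBSO)-2-ethenyl-2,4-dimethylpent-3-en-1-yl]-4-(TBDPSO-methyl)-5-oxooxolane-3-carbaldehyde | C=C[C@](C=C(C)C)(C)[C@H](O[Si](C)(C)C(C)(C)C)[C@@H]1OC(=O)[C@H](CO[Si](c2ccccc2)(c2ccccc2)C(C)(C)C)[C@H]1C=O | intermediate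
25 | 9α-(TBSO)-13-(TBDPSO)-6α-hydroxy-11βH-elema-1,3-dien-12,8α-olide (5αH, 7αH, 8βH, 10β-methyl) | C=C[C@]1(C)[C@H](O[Si](C)(C)C(C)(C)C)[C@@H]2OC(=O)[C@H](CO[Si](c3ccccc3)(c3ccccc3)C(C)(C)C)[C@H]2[C@H](O)[C@H]1C(C)=C | intermediate
26 | 9α-(TBSO)-13-(TBDPSO)-6-oxo-11βH-elema-1,3-dien-12,8α-olide | C=C[C@]1(C)[C@H](O[Si](C)(C)C(C)(C)C)[C@@H]2OC(=O)[C@H](CO[Si](c3ccccc3)(c3ccccc3)C(C)(C)C)[C@H]2C(=O)[C@H]1C(C)=C | intermediate
27 | 9α-(TBSO)-13-(TBDPSO)-6β-hydroxy-11βH-elema-1,3-dien-12,8α-olide | C=C[C@]1(C)[C@H](O[Si](C)(C)C(C)(C)C)[C@@H]2OC(=O)[C@H](CO[Si](c3ccccc3)(c3ccccc3)C(C)(C)C)[C@H]2[C@@H](O)[C@H]1C(C)=C | intermediate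
28 | 6β-acetoxy-9α-(TBSO)-13-(TBDPSO)-11βH-elema-1,3-dien-12,8α-olide | C=C[C@]1(C)[C@H](O[Si](C)(C)C(C)(C)C)[C@@H]2OC(=O)[C@H](CO[Si](c3ccccc3)(c3ccccc3)C(C)(C)C)[C@H]2[C@@H](OC(C)=O)[C@H]1C(C)=C | intermediate
29 | 6β-acetoxy-9α,13-dihydroxy-11βH-elema-1,3-dien-12,8α-olide | C=C[C@]1(C)[C@H](O)[C@@H]2OC(=O)[C@H](CO)[C@H]2[C@@H](OC(C)=O)[C@H]1C(C)=C | intermediate
30 | 6β-acetoxy-9α-hydroxy-13-(methanesulfonyloxy)-11βH-elema-1,3-dien-12,8α-olide | C=C[C@]1(C)[C@H](O)[C@@H]2OC(=O)[C@H](COS(C)(=O)=O)[C@H]2[C@@H](OC(C)=O)[C@H]1C(C)=C | intermediate (not isolated)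
31 | 6β-acetoxy-9α-hydroxyelema-1,3,11(13)-trien-12,8α-olide | C=C[C@]1(C)[C@H](O)[C@@H]2OC(=O)C(=C)[C@H]2[C@@H](OC(C)=O)[C@H]1C(C)=C | intermediate
32 | (2Z)-2-methylbut-2-enoic acid (angelic acid) | C/C=C(/C)C(=O)O | starting material
33 | (2Z)-2-methylbut-2-enoic 2,4,6-trichlorobenzoic anhydride | C/C=C(/C)C(=O)OC(=O)c1c(Cl)cc(Cl)cc1Cl | intermediate (not isolated)
34 | 6β-acetoxy-9α-[(2Z)-2-methylbut-2-enoyloxy]elema-1,3,11(13)-trien-12,8α-olide | C=C[C@]1(C)[C@H](OC(=O)/C(C)=C\C)[C@@H]2OC(=O)C(=C)[C@H]2[C@@H](OC(C)=O)[C@H]1C(C)=C | intermediate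
35 | 6β-acetoxy-9α-[(2Z)-2-methylbut-2-enoyloxy]-15-hydroxyelema-1,3,11(13)-trien-12,8α-olide | C=C[C@]1(C)[C@H](OC(=O)/C(C)=C\C)[C@@H]2OC(=O)C(=C)[C@H]2[C@@H](OC(C)=O)[C@H]1C(=C)CO | intermediate
36 | (5R,6S,7S,8R,9S,10S)-6-acetoxy-9-[(2Z)-2-methylbut-2-enoyloxy]-15-oxoelema-1,3,11(13)-trien-12,8-olide | C=C[C@]1(C)[C@H](OC(=O)/C(C)=C\C)[C@@H]2OC(=O)C(=C)[C@H]2[C@@H](OC(C)=O)[C@H]1C(=C)C=O | target

**Step count and risk**
Total step count: 29. Longest linear sequence: 23 steps (steps 1–8, then 15–29); the boronate branch is steps 9–14.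

Most likely to fail, first: step 21 (ene ring closure next to the quaternary C10). The fallback sets out from aldehyde 22. A Wittig reaction with [1-methyl-2-(trimethylsilyl)ethylidene]triphenylphosphorane gives the allylsilane F1. Acetal hydrolysis (PPTS, acetone/H2O) gives the silyl aldehyde F2. TiCl4 in CH2Cl2 at −78 °C then closes ring B by an intramolecular Hosomi–Sakurai allylation (SE2' at C5), in place of the ene reaction. This gives the same cyclohexanol as a C6 mixture (25 and its epimer 27); the mixture is oxidised as in step 22 and the fallback comes back to the route at ketone 26.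

Second: step 27 (angeloylation of the hindered axial C9 hydroxyl). The fallback sets out from alcohol 31. DCC/DMAP coupling with 2-[bis(2,2,2-trifluoroethoxy)phosphoryl]propanoic acid gives the phosphonate ester F3; this acylation runs through a phosphonoketene and is less sensitive to hindrance. KN(SiMe3)2/18-crown-6 in THF at −78 °C followed by acetaldehyde (Still–Gennari Z-selective olefination) then builds the angelate double bond on the substrate and comes back to the route at 34.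

Third: step 28 (late SeO2 oxidation in the presence of two enoates). The fallback sets out from 34. Ene-type allylic chlorination of the isopropenyl group with HOCl (Ca(OCl)2, CO2, CH2Cl2/H2O, 0 °C) gives the allylic chloride F4. Ganem oxidation with N-methylmorpholine N-oxide (MeCN, rt → 40 °C) turns CH2Cl directly into CHO and comes back to the route at target 36, bypassing 35.

**Further compounds**
F1 | step 21 | allylsilane, side chain (1S,2S,3E)-1-(TBSO)-2-ethenyl-2,4-dimethyl-5-(trimethylsilyl)pent-3-en-1-yl on the (3S,4R,5R)-lactone acetal (E shown; the Z isomer reacts alike) | C=C[C@](/C=C(\C)C[Si](C)(C)C)(C)[C@H](O[Si](C)(C)C(C)(C)C)[C@@H]1OC(=O)[C@H](CO[Si](c2ccccc2)(c2ccccc2)C(C)(C)C)[C@H]1C(OC)OC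
F2 | step 21 | silyl aldehyde, the C6 aldehyde corresponding to F1 | C=C[C@](/C=C(\C)C[Si](C)(C)C)(C)[C@H](O[Si](C)(C)C(C)(C)C)[C@@H]1OC(=O)[C@H](CO[Si](c2ccccc2)(c2ccccc2)C(C)(C)C)[C@H]1C=O
F3 | step 27 | phosphonate ester, 9α-O-{2-[bis(2,2,2-trifluoroethoxy)phosphoryl]propanoyl} derivative of 31 (both epimers at the phosphorus-bearing carbon) | C=C[C@]1(C)[C@H](OC(=O)C(C)P(=O)(OCC(F)(F)F)OCC(F)(F)F)[C@@H]2OC(=O)C(=C)[C@H]2[C@@H](OC(C)=O)[C@H]1C(C)=C
F4 | step 28 | allylic chloride, 15-chloro derivative of 34 | C=C[C@]1(C)[C@H](OC(=O)/C(C)=C\C)[C@@H]2OC(=O)C(=C)[C@H]2[C@@H](OC(C)=O)[C@H]1C(=C)CCl
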